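Each indole is bonded to the central tetramethoxybenzene through C3 and keeps an unsubstituted C2–H, so both pyrrole rings are disconnected at N1–C2 to 1-(2-nitroaryl)vinyl arms. A single palladium/CO reductive N-heteroannulation then removes the oxygen atoms of both nitro groups and closes both five-membered rings onto the alkene CH2 termini. Its substrate is 1,4-bis[1-(2-nitroaryl)vinyl]-2,3,5,6-tetramethoxybenzene, with a 4-methoxy group on one nitroarene and a 5-benzyloxy group on the other, assembled by two successive Barluenga couplings of 1,4-dibromo-2,3,5,6-tetramethoxybenzene with nitroacetophenone tosylhydrazones. Hydrogenolysis of the benzyl ether finishes the synthesis.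

Key step: step 7

Remark: a substituent para to the vinyl-bearing carbon of a 2-nitroaryl arm ends at indole C6 and one para to the nitro group ends at C5, which fixes the arms as 4-methoxy-2-nitrophenyl and 5-benzyloxy-2-nitrophenyl; hydrazone geometry is left undefined in the SMILES because both isomers give the same diazoalkane.

Step 1
Reactants: 1 1,2,4,5-tetramethoxybenzene
Product: 2 1,4-dibromo-2,3,5,6-tetramethoxybenzene
Conditions: Br2 (2.2 equiv), CH2Cl2, 0 °C to rt
Reagents that add atoms: bromine, BrBr
Why: Twofold electrophilic aromatic bromination, in which the two remaining ring hydrogens, each flanked by two ortho methoxy groups, are the only positions open to substitution, so no regiochemical question arises.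

Step 2
Reactants: 3 1-(4-methoxy-2-nitrophenyl)ethanone
Product: 4 N'-[1-(4-methoxy-2-nitrophenyl)ethylidene]-4-methylbenzenesulfonohydrazide
Conditions: TsNHNH2 (1.1 equiv), MeOH, 60 °C
Reagents that add atoms: p-toluenesulfonohydrazide, Cc1ccc(cc1)S(=O)(=O)NN
Why: Condensation of an aryl methyl ketone with tosylhydrazide (hydrazone formation) is routine, the nitro and methoxy groups are inert, and the product should crystallise from the cooled methanol.

Step 3
Reactants: 2 1,4-dibromo-2,3,5,6-tetramethoxybenzene; 4 N'-[1-(4-methoxy-2-nitrophenyl)ethylidene]-4-methylbenzenesulfonohydrazide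
Product: 6 1-bromo-2,3,5,6-tetramethoxy-4-[1-(4-methoxy-2-nitrophenyl)vinyl]benzene, via 1-(1-diazoethyl)-4-methoxy-2-nitrobenzene 5 (not isolated)
Conditions: 2 (3 equiv, excess recovered), Pd2(dba)3 (2.5 mol %), XPhos (10 mol %), LiOt-Bu (2.4 equiv), 1,4-dioxane, 100 °C
Reagents that add atoms: none
Why: Barluenga coupling, in which LiOt-Bu turns 4 into diazoalkane 5 (Bamford–Stevens), the arylpalladium bromide from oxidative addition of 2 traps it as a palladium carbene, and aryl migration followed by β-hydride elimination from the methyl group gives the 1,1-diarylethylene, while the excess of 2 and the slightly higher reactivity of its C–Br bonds compared with the one left in 6 should hold the reaction at mono-coupling.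

Step 4
Reactants: 7 1-(5-hydroxy-2-nitrophenyl)ethanone
Product: 8 1-(5-benzyloxy-2-nitrophenyl)ethanone
Conditions: BnBr (1.1 equiv), K2CO3 (1.0 equiv), DMF, rt
Reagents that add atoms: benzyl bromide, BrCc1ccccc1
Why: Williamson ether synthesis, in which the phenol, acidified by the para nitro group, is deprotonated by carbonate and alkylated on oxygen by the benzylic bromide without touching the ketone.

Step 5
Reactants: 8 1-(5-benzyloxy-2-nitrophenyl)ethanone
Product: 9 N'-[1-(5-benzyloxy-2-nitrophenyl)ethylidene]-4-methylbenzenesulfonohydrazide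
Conditions: TsNHNH2 (1.1 equiv), MeOH, 60 °C
Reagents that add atoms: p-toluenesulfonohydrazide, Cc1ccc(cc1)S(=O)(=O)NN
Why: The same tosylhydrazone condensation as in step 2, with the benzyl ether and nitro group as spectators.

Step 6
Reactants: 6 1-bromo-2,3,5,6-tetramethoxy-4-[1-(4-methoxy-2-nitrophenyl)vinyl]benzene; 9 N'-[1-(5-benzyloxy-2-nitrophenyl)ethylidene]-4-methylbenzenesulfonohydrazide
Product: 11 1-[1-(5-benzyloxy-2-nitrophenyl)vinyl]-2,3,5,6-tetramethoxy-4-[1-(4-methoxy-2-nitrophenyl)vinyl]benzene, via 4-benzyloxy-2-(1-diazoethyl)-1-nitrobenzene 10 (not isolated)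
Conditions: 9 (1.3 equiv), Pd2(dba)3 (5 mol %), XPhos (20 mol %), LiOt-Bu (2.4 equiv per 9), 1,4-dioxane, 100 °C
Reagents that add atoms: none
Why: Second Barluenga coupling at the remaining C–Br bond, where the bulky electron-rich XPhos ligand promotes oxidative addition into the doubly ortho-substituted bromide, the carbene formed from diazoalkane 10 inserts and eliminates as in step 3, and the first alkene, both nitro groups and the benzyl ether tolerate the hindered alkoxide base.

Step 7
Reactants: 11 1-[1-(5-benzyloxy-2-nitrophenyl)vinyl]-2,3,5,6-tetramethoxy-4-[1-(4-methoxy-2-nitrophenyl)vinyl]benzene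
Product: 14 5-benzyloxy-3-[2,3,5,6-tetramethoxy-4-(6-methoxy-1H-indol-3-yl)phenyl]-1H-indole, via 6-methoxyindole nitrostyrene 12 (not isolated), via 5-benzyloxyindole nitrostyrene 13 (not isolated)
Conditions: Pd(OAc)2 (10 mol %), 1,10-phenanthroline (20 mol %), CO (6 atm), DMF, 120 °C, pressure vessel
Reagents that add atoms: none
Why: CO deoxygenates each nitro group at the palladium–phenanthroline centre, which shuttles between divalent and zerovalent palladium and releases CO2, to give a nitrosoarene or palladium-bound nitrene equivalent whose nitrogen attacks the terminal CH2 of the ortho 1-arylvinyl group; a hydrogen shift and a second CO-driven deoxygenation of the N-oxygenated intermediate then deliver the aromatic N–H indole. This is the palladium-catalysed reductive N-heteroannulation of 2-nitrostyrenes with CO, a catalytic Cadogan–Sundberg-type indole synthesis that is established for α-aryl-2-nitrostyrenes giving 3-arylindoles. Each of the two pyrrole rings closes in a five-membered, formally 5-endo, mode by N1–C2 bond formation, the 6-methoxyindole from the 4-methoxy-2-nitrophenyl arm and the 5-benzyloxyindole from the 5-benzyloxy-2-nitrophenyl arm, and the arms react independently through the half-cyclised compounds 12 and 13. No stereocentre is created. Only chemoselectivity is needed: each nitrogen can reach nothing but the CH2 of its own vinyl group, the fully substituted central ring has no C–H bond for a competing insertion, and the absence of H2 leaves the benzyl ether and the methyl ethers untouched.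

Step 8
Reactants: 14 5-benzyloxy-3-[2,3,5,6-tetramethoxy-4-(6-methoxy-1H-indol-3-yl)phenyl]-1H-indole
Product: 15 3-[2,3,5,6-tetramethoxy-4-(6-methoxy-1H-indol-3-yl)phenyl]-1H-indol-5-ol (target)
Conditions: H2 (1 atm), 10% Pd/C, EtOAc–MeOH, rt, work-up under argon
Reagents that add atoms: none
Why: Hydrogenolysis of a benzyl aryl ether over palladium on carbon is fast at 1 atm and room temperature, conditions under which the indole rings and the methyl ethers should not be reduced.

Compound list
1 | 1,2,4,5-tetramethoxybenzene | COc1cc(OC)c(OC)cc1OC | starting material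
2 | 1,4-dibromo-2,3,5,6-tetramethoxybenzene | COc1c(Br)c(OC)c(OC)c(Br)c1OC | intermediate
3 | 1-(4-methoxy-2-nitrophenyl)ethanone | CC(=O)c1ccc(OC)cc1[N+](=O)[O-] | starting material
4 | N'-[1-(4-methoxy-2-nitrophenyl)ethylidene]-4-methylbenzenesulfonohydrazide | CC(=NNS(=O)(=O)c1ccc(C)cc1)c1ccc(OC)cc1[N+](=O)[O-] | intermediate
5 | 1-(1-diazoethyl)-4-methoxy-2-nitrobenzene | CC(=[N+]=[N-])c1ccc(OC)cc1[N+](=O)[O-] | intermediate (formed in the flask, not isolated)
6 | 1-bromo-2,3,5,6-tetramethoxy-4-[1-(4-methoxy-2-nitrophenyl)vinyl]benzene | C=C(c1ccc(OC)cc1[N+](=O)[O-])c1c(OC)c(OC)c(Br)c(OC)c1OC | intermediate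
7 | 1-(5-hydroxy-2-nitrophenyl)ethanone | CC(=O)c1cc(O)ccc1[N+](=O)[O-] | starting material
8 | 1-(5-benzyloxy-2-nitrophenyl)ethanone | CC(=O)c1cc(OCc2ccccc2)ccc1[N+](=O)[O-] | intermediate
9 | N'-[1-(5-benzyloxy-2-nitrophenyl)ethylidene]-4-methylbenzenesulfonohydrazide | CC(=NNS(=O)(=O)c1ccc(C)cc1)c1cc(OCc2ccccc2)ccc1[N+](=O)[O-] | intermediate
10 | 4-benzyloxy-2-(1-diazoethyl)-1-nitrobenzene | CC(=[N+]=[N-])c1cc(OCc2ccccc2)ccc1[N+](=O)[O-] | intermediate (formed in the flask, not isolated)
11 | 1-[1-(5-benzyloxy-2-nitrophenyl)vinyl]-2,3,5,6-tetramethoxy-4-[1-(4-methoxy-2-nitrophenyl)vinyl]benzene | C=C(c1ccc(OC)cc1[N+](=O)[O-])c1c(OC)c(OC)c(C(=C)c2cc(OCc3ccccc3)ccc2[N+](=O)[O-])c(OC)c1OC | intermediate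
12 | 3-{4-[1-(5-benzyloxy-2-nitrophenyl)vinyl]-2,3,5,6-tetramethoxyphenyl}-6-methoxy-1H-indole | COc1ccc2c(-c3c(OC)c(OC)c(C(=C)c4cc(OCc5ccccc5)ccc4[N+](=O)[O-])c(OC)c3OC)c[nH]c2c1 | intermediate (formed in the flask, not isolated)
13 | 5-benzyloxy-3-{2,3,5,6-tetramethoxy-4-[1-(4-methoxy-2-nitrophenyl)vinyl]phenyl}-1H-indole | C=C(c1ccc(OC)cc1[N+](=O)[O-])c1c(OC)c(OC)c(-c2c[nH]c3ccc(OCc4ccccc4)cc23)c(OC)c1OC | intermediate (formed in the flask, not isolated)
14 | 5-benzyloxy-3-[2,3,5,6-tetramethoxy-4-(6-methoxy-1H-indol-3-yl)phenyl]-1H-indole | COc1ccc2c(-c3c(OC)c(OC)c(-c4c[nH]c5ccc(OCc6ccccc6)cc45)c(OC)c3OC)c[nH]c2c1 | intermediate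
15 | 3-[2,3,5,6-tetramethoxy-4-(6-methoxy-1H-indol-3-yl)phenyl]-1H-indol-5-ol | COc1ccc2c(-c3c(OC)c(OC)c(-c4c[nH]c5ccc(O)cc45)c(OC)c3OC)c[nH]c2c1 | target

Total step count: 8
Longest linear sequence: 5 steps (for example steps 4, 5, 6, 7 and 8 from compound 7; the branches from 1 and from 3 are equally long)

Steps most likely to fail

Step 7. The double annulation may stall after one ring has closed, or drift towards over-reduction to anilines or incomplete deoxygenation, because the twisted and crowded 1,1-diarylethylene arms present their CH2 termini poorly to nitrogen. The fallback sets out from 11 and replaces the nitrene-type closure by a condensation. Hydroboration–oxidation of both alkenes (BH3·SMe2, THF, 0 °C to rt, then NaBO3·4H2O) should place oxygen on the terminal carbons and give 2-{4-[1-(5-benzyloxy-2-nitrophenyl)-2-hydroxyethyl]-2,3,5,6-tetramethoxyphenyl}-2-(4-methoxy-2-nitrophenyl)ethanol F1. Its two stereocentres form as a mixture and are erased later, and borane leaves nitroarenes alone at room temperature. Dess–Martin periodinane (NaHCO3, CH2Cl2, 0 °C) should give the dialdehyde 2-{4-[1-(5-benzyloxy-2-nitrophenyl)-2-oxoethyl]-2,3,5,6-tetramethoxyphenyl}-2-(4-methoxy-2-nitrophenyl)acetaldehyde F2, which is used at once. Reduction of both nitro groups with Fe powder in AcOH–EtOH at 80 °C lets each aniline condense with its neighbouring aldehyde, the classical reductive cyclisation of a 2-nitrophenylacetaldehyde. Loss of water and tautomerisation close both pyrrole rings, and the benzyl ether survives, so the route is rejoined at 14.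

Step 3. Mono-selectivity may be lost: coupling may run on at the second C–Br bond, and the mono- and bis-adducts then have to be separated at the cost of hydrazone 4. The fallback sets out from 2 and replaces statistical control by a chemically differentiated dihalide. One bromine–lithium exchange (n-BuLi, 1.0 equiv, THF, −78 °C) should give (4-bromo-2,3,5,6-tetramethoxyphenyl)lithium F3, which is quenched with I2 to give 1-bromo-4-iodo-2,3,5,6-tetramethoxybenzene F4. Barluenga coupling of F4 with 4 (1.05 equiv; Pd2(dba)3, XPhos, LiOt-Bu, 1,4-dioxane, 70–80 °C), again through diazoalkane 5, should then occur at the C–I bond only, because oxidative addition into aryl iodides is markedly faster than into the hindered aryl bromide. The route is rejoined at 6.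

Step 6. Oxidative addition into the electron-rich, doubly ortho-substituted C–Br bond of 6 may be slower than the base-induced loss of the diazoalkane (azine formation), and tert-butoxide at 100 °C may attack the aryl ether para to the nitro group. The fallback sets out from 6 and exchanges the carbene coupling for a base-free Kosugi–Migita–Stille coupling. Purchased 3-bromo-4-nitrophenol F5 is benzylated (BnBr, K2CO3, DMF) to 4-benzyloxy-2-bromo-1-nitrobenzene F6. Sonogashira coupling with trimethylsilylacetylene (PdCl2(PPh3)2, CuI, Et3N, 60 °C) should give [(5-benzyloxy-2-nitrophenyl)ethynyl]trimethylsilane F7, and K2CO3 in MeOH frees 4-benzyloxy-2-ethynyl-1-nitrobenzene F8. Palladium-catalysed hydrostannation (Bu3SnH, PdCl2(PPh3)2, THF, rt) should place tin on the internal carbon, since ortho-substituted arylalkynes are known to give the α-isomer, and so give tributyl[1-(5-benzyloxy-2-nitrophenyl)vinyl]stannane F9. Coupling of F9 with 6 (Pd(PPh3)4, CuI, DMF, 100 °C) rejoins the route at 11.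

Further compounds
F1 | step 7 | 2-{4-[1-(5-benzyloxy-2-nitrophenyl)-2-hydroxyethyl]-2,3,5,6-tetramethoxyphenyl}-2-(4-methoxy-2-nitrophenyl)ethanol (mixture of diastereomers) | OCC(c1ccc(OC)cc1[N+](=O)[O-])c1c(OC)c(OC)c(C(CO)c2cc(OCc3ccccc3)ccc2[N+](=O)[O-])c(OC)c1OC
F2 | step 7 | 2-{4-[1-(5-benzyloxy-2-nitrophenyl)-2-oxoethyl]-2,3,5,6-tetramethoxyphenyl}-2-(4-methoxy-2-nitrophenyl)acetaldehyde (mixture of diastereomers) | O=CC(c1ccc(OC)cc1[N+](=O)[O-])c1c(OC)c(OC)c(C(C=O)c2cc(OCc3ccccc3)ccc2[N+](=O)[O-])c(OC)c1OC
F3 | step 3 | (4-bromo-2,3,5,6-tetramethoxyphenyl)lithium | [Li]c1c(OC)c(OC)c(Br)c(OC)c1OC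
F4 | step 3 | 1-bromo-4-iodo-2,3,5,6-tetramethoxybenzene | COc1c(Br)c(OC)c(OC)c(I)c1OC
F5 | step 6 | 3-bromo-4-nitrophenol (purchased) | Oc1ccc([N+](=O)[O-])c(Br)c1
F6 | step 6 | 4-benzyloxy-2-bromo-1-nitrobenzene | [O-][N+](=O)c1ccc(OCc2ccccc2)cc1Br
F7 | step 6 | [(5-benzyloxy-2-nitrophenyl)ethynyl]trimethylsilane | C[Si](C)(C)C#Cc1cc(OCc2ccccc2)ccc1[N+](=O)[O-]
F8 | step 6 | 4-benzyloxy-2-ethynyl-1-nitrobenzene | C#Cc1cc(OCc2ccccc2)ccc1[N+](=O)[O-]
F9 | step 6 | tributyl[1-(5-benzyloxy-2-nitrophenyl)vinyl]stannane | C=C(c1cc(OCc2ccccc2)ccc1[N+](=O)[O-])[Sn](CCCC)(CCCC)CCCC
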